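The cyclopentenone is disconnected at C12–C13 and traced back to a squarate-derived cyclobutenone that carries the drimane as an alkynyl carbinol. The key step exploits the exocyclic C11=C12 alkene, whose carbon C12 sits in the C12–C16 ring between two oxidised carbons (C13 and C16), with C9 cis to C13. A palladium-triggered 1,2-shift of acyl carbon C13 onto the alkyne expands the four-membered ring to the five-membered one, sets that alkene geometry and leaves C13, C15 and C16 chemically distinct, all in one operation. The precursor is the adduct of an 8-O-silylated 8-epi-drimanyl acetylide with isopropyl semisquarate, made from (+)-sclareolide and diisopropyl squarate.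

Key step: step 9

Numbering: drimane C1–C10 as usual, C11 the carbon on C9, C12 the ring carbon of the exocyclic alkene, C13 the enol carbon, C14 the ring CH, C15 the ketone carbon, C16 the CHCl carbon.

Assumption: the vinylogous acid of the target is treated as a rapidly equilibrating pair of enol tautomers, so hydrolysis at C15 should deliver the C13-enol form as drawn.

Checks on the structures:
- The target is 8β-hydroxy-8α-methyl, the opposite of sclareolide at C8, so the C8 epimerisation in step 1 is required.
- C16 of the target is R.
- Precursor 14 is used as both C16 carbinol epimers (left undefined in its SMILES), because this centre becomes a ketone in step 9.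
- From step 9 onward no base is used, because C9–H is γ-acidic through the alkylidene dione.

Step 1
Reactants: 1 (+)-sclareolide
Product: 2 8-epi-sclareolide
Conditions: conc. H2SO4, HCO2H, 50 °C
Reagents that add atoms: none
Why: Acid-catalysed lactone epimerisation, in which reversible ionisation of the tertiary C8–O bond lets the carboxylic acid re-close on the β face to the more stable cis-fused lactone, setting the 8β-O/8α-methyl configuration while C5, C9 and C10 are untouched.

Step 2
Reactants: 2 8-epi-sclareolide
Product: 4 11-hydroxy-8-epi-sclareolide, via potassium lactone enolate 3 (not isolated)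
Conditions: KN(SiMe3)2, THF, −78 °C; then 3-phenyl-2-(phenylsulfonyl)oxaziridine, −78 °C; aq. NH4Cl
Reagents that add atoms: 3-phenyl-2-(phenylsulfonyl)oxaziridine, O=S(=O)(c1ccccc1)N1OC1c1ccccc1
Why: Enolate α-hydroxylation with an N-sulfonyloxaziridine, expected on the convex face of the cis-fused bicycle (OH cis to H-9, 11S); this new centre is irrelevant because step 4 turns the carbon into the aldehyde.

Step 3
Reactants: 4 11-hydroxy-8-epi-sclareolide
Product: 5 8-epi-homodrimane-8β,11,12-triol
Conditions: LiAlH4, THF, 0 °C → rt; H2O/aq. NaOH work-up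
Reagents that add atoms: none
Why: Hydride reduction of the lactone to the diol, which exposes the vicinal 11,12-diol and frees the tertiary C8 alcohol without touching a stereocentre.

Step 4
Reactants: 5 8-epi-homodrimane-8β,11,12-triol
Product: 6 8β-hydroxy-8-epi-driman-11-al
Conditions: NaIO4, THF/H2O, 0 °C → rt
Reagents that add atoms: none
Why: Malaprade glycol cleavage, which cuts only the vicinal diol, removes the former lactone carbonyl carbon as formaldehyde and leaves the C11 aldehyde under cold, near-neutral conditions that spare the epimerisable C9 and the retro-aldol-prone β-hydroxy aldehyde.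

Step 5
Reactants: 6 8β-hydroxy-8-epi-driman-11-al
Product: 7 8β-(triethylsilyloxy)-8-epi-driman-11-al
Conditions: Et3SiOTf, 2,6-lutidine, CH2Cl2, −78 °C
Reagents that add atoms: triethylsilyl trifluoromethanesulfonate, CC[Si](CC)(CC)OS(=O)(=O)C(F)(F)F
Why: Silyl ether formation with a silyl triflate and a hindered pyridine base, the standard way to cap a tertiary alcohol, run cold so that the aldehyde is not enolised and C9 is kept.

Step 6
Reactants: 7 8β-(triethylsilyloxy)-8-epi-driman-11-al; 8 dimethyl (1-diazo-2-oxopropyl)phosphonate
Product: 9 8-O-triethylsilyl-8-epi-drimanyl acetylene (C9–C11≡C12–H)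
Conditions: K2CO3, MeOH, 0 °C → rt
Reagents that add atoms: none
Why: Ohira–Bestmann (Seyferth–Gilbert) homologation, in which the diazophosphonate anion released by methanolysis adds to the aldehyde and loss of dimethyl phosphate and N2 gives an alkylidene carbene that rearranges to the terminal alkyne, the carbonate/methanol medium at 0 °C being mild enough to hold the C9 configuration.

Step 7
Reactants: 10 diisopropyl squarate
Product: 12 3-isopropoxycyclobut-3-ene-1,2-dione, via 4-hydroxy-2,3-diisopropoxycyclobut-2-enone 11 (not isolated)
Conditions: LiAlH(Ot-Bu)3, THF, −78 → −20 °C; then conc. aq. HCl, CH2Cl2, rt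
Reagents that add atoms: none
Why: Selective mono-1,2-reduction of one squarate carbonyl by the bulky hydride, then acid-catalysed allylic transposition with loss of isopropanol, the established route to the semisquarate.

Step 8
Reactants: 9 8-O-triethylsilyl-8-epi-drimanyl acetylene; 12 3-isopropoxycyclobut-3-ene-1,2-dione
Product: 14 4-(8-O-triethylsilyl-8-epi-drimanylethynyl)-4-hydroxy-3-isopropoxycyclobut-2-enone, via lithium acetylide 13 (not isolated)
Conditions: n-BuLi, THF, −78 °C; then 12, −78 °C; aq. NH4Cl at −78 °C
Reagents that add atoms: none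
Why: Acetylide 1,2-addition to a cyclobutenedione, which occurs at the more electrophilic carbonyl next to the isopropoxy-bearing carbon and not at the vinylogous ester carbonyl, giving the carbinol as a C16 epimer mixture that converges in step 9.

Step 9
Reactants: 14 4-(8-O-triethylsilyl-8-epi-drimanylethynyl)-4-hydroxy-3-isopropoxycyclobut-2-enone
Product: 16 2-(8-O-triethylsilyl-8-epi-drimanylmethylidene)-4-isopropoxycyclopent-4-ene-1,3-dione (C9 cis to C13), via vinylpalladium trifluoroacetate 15 (not isolated)
Conditions: Pd(O2CCF3)2 (10 mol %), THF, 20 °C; used at once in step 10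
Reagents that add atoms: none
Why: Pd(O2CCF3)2 (divalent palladium) π-activates the C11≡C12 alkyne, and the strained cyclobutenol responds with a semipinacol-type 1,2-shift of acyl carbon C13 from C16 to C12 on the face opposite the metal, while C16 becomes a ketone and the carbinol proton cleaves the C11–Pd bond of 15 with retention, returning the catalyst. The closest known reaction type is the palladium-catalysed ring expansion of 4-alkynyl-4-hydroxycyclobutenones to 2-alkylidenecyclopent-4-ene-1,3-diones. The C12–C16 ring is closed by ring expansion (four to five through a 1,2-shift), not by an end-to-end cyclisation, so no exo or endo closure mode applies. No stereocentre is formed and the C16 carbinol centre is erased; the only new stereo-element is the C11=C12 geometry, fixed by anti addition across the alkyne and retentive protonolysis so that C9 ends cis to C13. The step needs acyl (C13) and not vinyl (C15) migration, which is secured because C15 is an oxygen-bearing enone β-carbon of low migratory aptitude whose shift would break the vinylogous ester, and it needs the C8 oxygen kept off the activated alkyne, which the triethylsilyl ether secures. Neutral conditions and room temperature (heat would open the cyclobutenone to a vinylketene) protect the geometry of the doubly activated alkylidene.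

Step 10
Reactants: 16 2-(8-O-triethylsilyl-8-epi-drimanylmethylidene)-4-isopropoxycyclopent-4-ene-1,3-dione
Product: 17 (4S)-5-(8-O-triethylsilyl-8-epi-drimanylmethylidene)-4-hydroxy-3-isopropoxycyclopent-2-en-1-one (16S alcohol)
Conditions: (S)-1-methyl-3,3-diphenyltetrahydro-1H,3H-pyrrolo[1,2-c][1,3,2]oxazaborole (20 mol %), catecholborane, toluene/CH2Cl2, −78 °C; MeOH, pH 7 buffer
Reagents that add atoms: none
Why: Corey–Bakshi–Shibata reduction, in which hydride is delivered 1,2 to C16 (the only carbonyl not deactivated as a vinylogous ester) and the (S)-catalyst is chosen on the model that treats the alkylidene flank with its in-plane C11–H as the large group and the C15 alkoxy flank as the small one, which predicts the 16S alcohol, while −78 °C suppresses uncatalysed conjugate reduction.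

Step 11
Reactants: 17 (16S) alcohol
Product: 19 (4R)-5-(8-O-triethylsilyl-8-epi-drimanylmethylidene)-4-chloro-3-isopropoxycyclopent-2-en-1-one (16R chloride), via alkoxyphosphonium chloride 18 (not isolated)
Conditions: PPh3, hexachloroacetone, CH2Cl2, −20 → 0 °C
Reagents that add atoms: hexachloroacetone, ClC(Cl)(Cl)C(=O)C(Cl)(Cl)Cl
Why: Appel-type deoxychlorination, in which chloride displaces the alkoxyphosphonium group by SN2 with inversion (16S alcohol to 16R chloride); C16 has no β-hydrogen for elimination, and SN2′ attack would either create a cyclopentadienone (at C11) or hit an electron-rich enol ether carbon (at C14), so direct substitution is favoured.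

Step 12
Reactants: 19 (16R) chloride
Product: 20 target, (5R)-5-chloro-3-hydroxy-4-[(8β-hydroxy-8-epi-driman-11-ylidene)]cyclopent-2-en-1-one with C9 cis to C13
Conditions: 1 M aq. H2SO4, THF, 0 °C → rt
Reagents that add atoms: water, O
Why: Acid hydrolysis of the vinylogous ester (water adds at C15 and isopropanol leaves) together with acid cleavage of the triethylsilyl ether, using a non-nucleophilic counter-ion so that the C16 chloride is not exchanged and a water-rich medium that disfavours closure of the freed C8 hydroxyl onto C13.

Compound list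
1 | (+)-sclareolide | CC1(C)CCC[C@]2(C)[C@H]3CC(=O)O[C@]3(C)CC[C@@H]12 | starting material
2 | 8-epi-sclareolide (cis-fused lactone, 8β-O, 8α-methyl) | CC1(C)CCC[C@]2(C)[C@H]3CC(=O)O[C@@]3(C)CC[C@@H]12 | intermediate
3 | potassium enolate of 2 | CC1(C)CCC[C@]2(C)[C@H]3C=C([O-])O[C@@]3(C)CC[C@@H]12.[K+] | intermediate (not isolated)
4 | 11-hydroxy-8-epi-sclareolide (OH cis to H-9, 11S expected; either epimer serves) | CC1(C)CCC[C@]2(C)[C@H]3[C@H](O)C(=O)O[C@@]3(C)CC[C@@H]12 | intermediate
5 | 8-epi-homodrimane-8β,11,12-triol | CC1(C)CCC[C@]2(C)[C@@H]([C@H](O)CO)[C@@](C)(O)CC[C@@H]12 | intermediate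
6 | 8β-hydroxy-8-epi-driman-11-al (9β-CHO) | CC1(C)CCC[C@]2(C)[C@@H](C=O)[C@@](C)(O)CC[C@@H]12 | intermediate
7 | 8β-(triethylsilyloxy)-8-epi-driman-11-al | CC1(C)CCC[C@]2(C)[C@@H](C=O)[C@@](C)(O[Si](CC)(CC)CC)CC[C@@H]12 | intermediate
8 | dimethyl (1-diazo-2-oxopropyl)phosphonate | COP(=O)(OC)C(=[N+]=[N-])C(C)=O | starting material
9 | 8-O-triethylsilyl-8-epi-drimanyl acetylene (9β-ethynyl) | CC1(C)CCC[C@]2(C)[C@@H](C#C)[C@@](C)(O[Si](CC)(CC)CC)CC[C@@H]12 | intermediate
10 | diisopropyl squarate | CC(C)OC1=C(OC(C)C)C(=O)C1=O | starting material
11 | 4-hydroxy-2,3-diisopropoxycyclobut-2-enone (racemic) | CC(C)OC1=C(OC(C)C)C(=O)C1O | intermediate (not isolated)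
12 | 3-isopropoxycyclobut-3-ene-1,2-dione (isopropyl semisquarate) | CC(C)OC1=CC(=O)C1=O | intermediate
13 | lithium acetylide of 9 | CC1(C)CCC[C@]2(C)[C@@H](C#C[Li])[C@@](C)(O[Si](CC)(CC)CC)CC[C@@H]12 | intermediate (not isolated)
14 | 4-(8-O-triethylsilyl-8-epi-drimanylethynyl)-4-hydroxy-3-isopropoxycyclobut-2-enone (both C16 epimers) | CC1(C)CCC[C@]2(C)[C@@H](C#CC3(O)C(=O)C=C3OC(C)C)[C@@](C)(O[Si](CC)(CC)CC)CC[C@@H]12 | intermediate
15 | C11 vinylpalladium trifluoroacetate (Pd trans to C13) | CC1(C)CCC[C@]2(C)[C@@H](/C(=C3\C(=O)C=C(OC(C)C)C3=O)[Pd]OC(=O)C(F)(F)F)[C@@](C)(O[Si](CC)(CC)CC)CC[C@@H]12 | intermediate (not isolated)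
16 | 2-alkylidene-4-isopropoxycyclopent-4-ene-1,3-dione, 8-O-triethylsilyl, C9 cis to C13 | CC1(C)CCC[C@]2(C)[C@@H](/C=C3\C(=O)C=C(OC(C)C)C3=O)[C@@](C)(O[Si](CC)(CC)CC)CC[C@@H]12 | intermediate
17 | (16S)-alcohol, 5-alkylidene-4-hydroxy-3-isopropoxycyclopent-2-enone | CC1(C)CCC[C@]2(C)[C@@H](/C=C3\C(=O)C=C(OC(C)C)[C@H]3O)[C@@](C)(O[Si](CC)(CC)CC)CC[C@@H]12 | intermediate
18 | C16 alkoxytriphenylphosphonium chloride of 17 | CC1(C)CCC[C@]2(C)[C@@H](/C=C3\C(=O)C=C(OC(C)C)[C@H]3O[P+](c3ccccc3)(c3ccccc3)c3ccccc3)[C@@](C)(O[Si](CC)(CC)CC)CC[C@@H]12.[Cl-] | intermediate (not isolated)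
19 | (16R)-chloride, 5-alkylidene-4-chloro-3-isopropoxycyclopent-2-enone | CC1(C)CCC[C@]2(C)[C@@H](/C=C3\C(=O)C=C(OC(C)C)[C@@H]3Cl)[C@@](C)(O[Si](CC)(CC)CC)CC[C@@H]12 | intermediate
20 | CNP0279879.2 | CC1(C)CCC[C@]2(C)[C@@H](/C=C3\C(O)=CC(=O)[C@@H]3Cl)[C@@](C)(O)CC[C@@H]12 | target

Total step count: 12. Longest linear sequence: 11 steps (steps 1–6 and 8–12 from 1); step 7 is a one-step side branch.

Steps most likely to fail

Step 9 (key step). What may go wrong:
- isomerisation of the alkylidene geometry by reversible conjugate addition;
- competing vinyl migration;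
- loss of the silyl group, followed by attack of the C8 oxygen on the activated alkyne.

Fallback: sets out from aldehyde 7 and comes back at 16. Cyclopentane-1,2,4-trione (O=C1CC(=O)C(=O)C1) would be etherified with isopropanol (TsOH, benzene, water separator) to 4-isopropoxycyclopent-4-ene-1,3-dione F1. Knoevenagel condensation of F1 with 7 (ethylenediammonium diacetate, CH2Cl2, rt) should give 16 together with its C11=C12 geometric isomer F2. The two would be separated by chromatography and F2 re-equilibrated under the condensation conditions. Geometry is then set by separation and not by mechanism.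

Step 10. What may go wrong:
- poor or reversed facial selectivity, because both flanks of the C16 carbonyl are sp2 carbons of similar size;
- competing conjugate reduction of the s-cis enone.

Fallback: sets out from 16 and comes back at 17. Luche reduction (NaBH4, CeCl3·7H2O, MeOH, −78 °C) should give 17 and its (16R)-epimer F3 as separable diastereomers. F3 would be oxidised back to 16 with MnO2 in CH2Cl2 and recycled, so control by reagent is replaced by separation and recycling.

Step 12. What may go wrong:
- slow hydrolysis of the hindered isopropyl vinylogous ester;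
- on forcing, dehydration of the tertiary C8 alcohol, closure of the C8 hydroxyl onto C13, or epimerisation at C16.

Fallback: sets out from 19 and comes back at 20. Anhydrous dealkylation with BCl3 (CH2Cl2, −78 °C), which cleaves the isopropyl–oxygen bond and not the ring C–O bond, should give the 8-O-triethylsilyl vinylogous acid F4 after aqueous work-up. Buffered HF·pyridine (THF, 0 °C) would then remove the silyl group to give 20.

Further compounds
F1 | step 9 | 4-isopropoxycyclopent-4-ene-1,3-dione | CC(C)OC1=CC(=O)CC1=O
F2 | step 9 | C11=C12 geometric isomer of 16 (C9 trans to C13) | CC1(C)CCC[C@]2(C)[C@@H](/C=C3/C(=O)C=C(OC(C)C)C3=O)[C@@](C)(O[Si](CC)(CC)CC)CC[C@@H]12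
F3 | step 10 | (16R)-epimer of alcohol 17 | CC1(C)CCC[C@]2(C)[C@@H](/C=C3\C(=O)C=C(OC(C)C)[C@@H]3O)[C@@](C)(O[Si](CC)(CC)CC)CC[C@@H]12
F4 | step 12 | 8-O-triethylsilyl ether of 20 | CC1(C)CCC[C@]2(C)[C@@H](/C=C3\C(O)=CC(=O)[C@@H]3Cl)[C@@](C)(O[Si](CC)(CC)CC)CC[C@@H]12
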